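**Retrosynthetic overview**
1. Target ⇐ dehydration of a tertiary α-ketol ⇐ carbene-catalysed acyloin closure of ring B (C4–C5 bond) from a keto aldehyde (allyl → CH2CHO).
2. Spiro nine-membered amino ketone (C12 quaternary, C13–O) ⇐ hydroxyl-directed epoxidation, then semipinacol 1,2-shift with 8→9 ring expansion of a cyclohexenyl azocanol.
3. Cyclohexenyl azocanol ⇐ Shapiro vinyl anion of the ring A ketone + N-formylazocan-5-one.
4. Ring A ketone (C7, C15 set) ⇐ silicon-tethered desymmetrising SOMO allyl transfer ⇐ cyclohexane-1,4-dione, MeMgBr, allyl(chloro)dimethylsilane.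
5. N-Formylazocan-5-one ⇐ ring-opening N-formylation of a pyrrolizidinium salt ⇐ dicyclopropyl ketone, HBr, NH3. Ring order: A given, C by expansion, B last.

Assumption: atom labels C1–C15 follow fawcettimine numbering (ring A = C7-C8-C15-C14-C13-C12, ring B = C4-C5-C6-C7-C12, ring C = N-C1-C2-C3-C4-C12-C11-C10-C9), and the catalyst enantiomer in step 4 is chosen to be the one that delivers (2R,4R)-10.

**Route**

Step 1
Reactants: 1 dicyclopropyl ketone
Product: 2 1,7-dibromoheptan-4-one
Conditions: 48% aq. HBr, 0 → 45 °C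
Reagents that add atoms: hydrogen bromide (Br)
Why: Acid-promoted homoconjugate ring opening of both cyclopropyl ketone units by bromide (the reverse of γ-halo ketone cyclisation) gives the open dibromo ketone; no stereocentre.

Step 2
Reactants: 2 1,7-dibromoheptan-4-one
Product: 5 5-oxoazocane-1-carbaldehyde, via hexahydropyrrolizinium bromide 3 (not isolated), via pyrrolizidin-7a-ol 4 (not isolated)
Conditions: NH3 (7 M in MeOH, excess), 0 °C → rt; evaporate; then K2CO3, H2O/CH2Cl2, HCO2CH2CF3, rt
Reagents that add atoms: ammonia (N); water (O); 2,2,2-trifluoroethyl formate (O=COCC(F)(F)F)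
Why: Condensation and double N-alkylation with ammonia give the bicyclic iminium salt 3 (the standard pyrrolizidine entry from 1,7-dihaloheptan-4-ones), and N-acylation of its pseudo-base 4 with C–N fragmentation (pseudo-base ring-opening acylation) releases the eight-membered amino ketone as its formamide; no stereocentre.

Step 3
Reactants: 6 cyclohexane-1,4-dione
Product: 8 4-{[dimethyl(prop-2-en-1-yl)silyl]oxy}-4-methylcyclohexan-1-one, via bromomagnesium alkoxide 7 (not isolated)
Conditions: MeMgBr (0.95 equiv), THF, −78 °C, 6 in 2.5-fold excess; then CH2=CHCH2SiMe2Cl, −78 °C → rt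
Reagents that add atoms: methylmagnesium bromide (C[Mg]Br); allyl(chloro)dimethylsilane (C=CC[Si](C)(C)Cl)
Why: Mono 1,2-addition of the Grignard reagent to the symmetrical dione and in situ O-silylation of the tertiary magnesium alkoxide; the product is achiral.

Step 4
Reactants: 8 4-{[dimethyl(prop-2-en-1-yl)silyl]oxy}-4-methylcyclohexan-1-one
Product: 10 (2R,4R)-4-hydroxy-4-methyl-2-(prop-2-en-1-yl)cyclohexan-1-one, via silanol ether 9 (not isolated)
Conditions: cis-5-benzyl-3-methyl-2-(5-methylfuran-2-yl)imidazolidin-4-one·TFA (20 mol%, of the enantiomeric series that gives (2R,4R)-10), (NH4)2Ce(NO3)6 (2.5 equiv), NaHCO3, H2O (2 equiv), DME, −20 °C, 0.02 M; then aq. citrate buffer pH 4, 0 °C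
Reagents that add atoms: none
Why: Proposed new method: silicon-tethered intramolecular SOMO allyl transfer with desymmetrisation – the chiral amine forms an enamine reversibly with either enantiotopic α-CH2, tetravalent cerium oxidises it to the 3π-electron radical cation, and the axial O–SiMe2–allyl tether (methyl equatorial) reaches the α-carbon only on the oxygen face through an eight-membered transition state, so the C–C bond forms cis to oxygen and only in the enamine whose tether face is not shielded by the catalyst; oxidation of the β-silyl radical and loss of silicon give 9, which hydrolyses on work-up, setting C7 and C15 together; the closest known reactions are the intermolecular SOMO α-allylation of cyclic ketones with allylsilanes, the intramolecular SOMO allylation of aldehydes and temporary silicon-tethered allyl transfers.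

Step 5
Reactants: 10 (2R,4R)-4-hydroxy-4-methyl-2-(prop-2-en-1-yl)cyclohexan-1-one
Product: 11 N'-[(1E,2R,4R)-4-hydroxy-4-methyl-2-(prop-2-en-1-yl)cyclohexylidene]-2,4,6-tri(propan-2-yl)benzenesulfonohydrazide
Conditions: 2,4,6-triisopropylbenzenesulfonohydrazide, THF, 4 Å MS, 0 °C → rt, no acid
Reagents that add atoms: 2,4,6-triisopropylbenzenesulfonohydrazide (CC(C)c1cc(C(C)C)c(S(=O)(=O)NN)c(C(C)C)c1)
Why: Acid-free condensation to the arenesulfonylhydrazone (Shapiro precursor) places the N-substituent anti to the substituted C7 and leaves the epimerisable α-stereocentre untouched.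

Step 6
Reactants: 11 trisylhydrazone of 10; 5 5-oxoazocane-1-carbaldehyde
Product: 14 5-hydroxy-5-[(4R,6R)-4-hydroxy-4-methyl-6-(prop-2-en-1-yl)cyclohex-1-en-1-yl]azocane-1-carbaldehyde, via vinyllithium 12 (not isolated), via vinylcerium dichloride 13 (not isolated)
Conditions: n-BuLi (3.1 equiv), THF, −78 → 0 °C; CeCl3, −78 °C; then 5 (1.3 equiv), −78 °C; aq. NH4Cl
Reagents that add atoms: none
Why: Shapiro reaction – syn-directed deprotonation at the unsubstituted α-CH2 and loss of N2 and sulfinate give the less substituted vinyllithium 12, transmetallation to cerium suppresses enolisation and attack on the formamide, and 1,2-addition to the ketone gives the tertiary allylic alcohol with C7 and C15 unchanged.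

Step 7
Reactants: 14 cyclohexenyl azocanol
Product: 16 (1S,3S,5R,6R)-1,3-dihydroxy-3-methyl-14-oxo-5-(prop-2-en-1-yl)-10-azaspiro[5.8]tetradecane-10-carbaldehyde, via epoxy alcohol 15 (not isolated)
Conditions: VO(acac)2 (5 mol%), t-BuOOH (1.1 equiv), CH2Cl2, 0 °C; then BF3·OEt2 (3 equiv), −78 → −30 °C
Reagents that add atoms: tert-butyl hydroperoxide (CC(C)(C)OO)
Why: Hydroxyl-directed epoxidation delivers oxygen to the ring face carrying the homoallylic C15–OH (syn to the C7 side chain, the other face being screened by the C15 methyl), and Lewis acid opening at tertiary C12 with anti 1,2-shift of a ring CH2 of the azocanol (semipinacol rearrangement of a 2,3-epoxy alcohol, 8→9 ring expansion) sets the C12 quaternary centre and C13–OH stereospecifically, with C11 trans to the C13 oxygen.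

Step 8
Reactants: 16 spiro dihydroxy ketone
Product: 17 (1S,3S,5R,6R)-10-formyl-3-methyl-14-oxo-5-(prop-2-en-1-yl)-10-azaspiro[5.8]tetradecane-1,3-diyl diacetate
Conditions: Ac2O (6 equiv), Sc(OTf)3 (3 mol%), MeCN, −20 °C
Reagents that add atoms: acetic anhydride (CC(=O)OC(C)=O)
Why: Lewis acid-catalysed acetylation esterifies the secondary and the tertiary alcohol at low temperature, and β-elimination at C13 is impossible because C12 is quaternary.

Step 9
Reactants: 17 allyl diacetate
Product: 19 (1S,3S,5S,6R)-10-formyl-3-methyl-14-oxo-5-(2-oxoethyl)-10-azaspiro[5.8]tetradecane-1,3-diyl diacetate, via ozonide 18 (not isolated)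
Conditions: O3, CH2Cl2, −78 °C; then Me2S, −78 °C → rt
Reagents that add atoms: ozone ([O-][O+]=O)
Why: Ozonolysis of the only alkene with reductive work-up gives the C5 aldehyde without touching any stereocentre.

Step 10
Reactants: 19 keto aldehyde
Product: 20 (4S,7S,12R,13S,15S)-4-hydroxy-5-oxo tricyclic α-ketol diacetate
Conditions: 2-(pentafluorophenyl)-6,7-dihydro-5H-pyrrolo[2,1-c][1,2,4]triazol-2-ium tetrafluoroborate (15 mol%), Et3N (15 mol%), toluene, 40 °C
Reagents that add atoms: none
Why: Carbene-catalysed intramolecular crossed aldehyde–ketone benzoin (acyloin) reaction – 5-exo attack of the Breslow intermediate on the C4 ketone closes ring B, necessarily cis-fused, and the C4 carbinol configuration is irrelevant because it is removed in the next step.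

Step 11
Reactants: 20 α-ketol
Product: 21 target CNP0137427.1
Conditions: Burgess reagent (methyl N-(triethylammoniosulfonyl)carbamate), toluene, 60 °C
Reagents that add atoms: none
Why: Burgess syn-elimination of the tertiary α-ketol can only occur toward C3 (C12 is quaternary) and gives the exocyclic enone with the ring-cis, (E) geometry.

**Compound list**
1 | dicyclopropyl ketone | O=C(C1CC1)C1CC1 | starting material
2 | 1,7-dibromoheptan-4-one | O=C(CCCBr)CCCBr | intermediate
3 | 1,2,3,5,6,7-hexahydropyrrolizin-4-ium bromide | [Br-].C1CC2=[N+](C1)CCC2 | intermediate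
4 | hexahydro-1H-pyrrolizin-7a-ol (pseudo-base of 3) | OC12CCCN1CCC2 | intermediate
5 | 5-oxoazocane-1-carbaldehyde | O=CN1CCCC(=O)CCC1 | intermediate
6 | cyclohexane-1,4-dione | O=C1CCC(=O)CC1 | starting material
7 | bromomagnesium 1-methyl-4-oxocyclohexan-1-olate | CC1(CCC(=O)CC1)O[Mg]Br | intermediate
8 | 4-{[dimethyl(prop-2-en-1-yl)silyl]oxy}-4-methylcyclohexan-1-one | C=CC[Si](C)(C)OC1(C)CCC(=O)CC1 | intermediate
9 | (2R,4R)-4-{[hydroxy(dimethyl)silyl]oxy}-4-methyl-2-(prop-2-en-1-yl)cyclohexan-1-one | O=C1CC[C@@](C)(O[Si](C)(C)O)C[C@H]1CC=C | intermediate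
10 | (2R,4R)-4-hydroxy-4-methyl-2-(prop-2-en-1-yl)cyclohexan-1-one (allyl cis to OH) | O=C1CC[C@@](C)(O)C[C@H]1CC=C | intermediate
11 | N'-[(1E,2R,4R)-4-hydroxy-4-methyl-2-(prop-2-en-1-yl)cyclohexylidene]-2,4,6-tri(propan-2-yl)benzenesulfonohydrazide | CC(C)c1cc(C(C)C)c(S(=O)(=O)N/N=C2\CC[C@@](C)(O)C[C@H]2CC=C)c(C(C)C)c1 | intermediate
12 | lithium (1R,5R)-4-lithio-1-methyl-5-(prop-2-en-1-yl)cyclohex-3-en-1-olate | [Li]C1=CC[C@@](C)(O[Li])C[C@H]1CC=C | intermediate
13 | lithium (1R,5R)-4-(dichloroceryl)-1-methyl-5-(prop-2-en-1-yl)cyclohex-3-en-1-olate | Cl[Ce](Cl)C1=CC[C@@](C)(O[Li])C[C@H]1CC=C | intermediate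
14 | 5-hydroxy-5-[(4R,6R)-4-hydroxy-4-methyl-6-(prop-2-en-1-yl)cyclohex-1-en-1-yl]azocane-1-carbaldehyde | O=CN1CCCC(O)(CCC1)C1=CC[C@@](C)(O)C[C@H]1CC=C | intermediate
15 | 5-hydroxy-5-[(1R,2R,4S,6S)-4-hydroxy-4-methyl-2-(prop-2-en-1-yl)-7-oxabicyclo[4.1.0]heptan-1-yl]azocane-1-carbaldehyde (epoxide cis to C15–OH and to the allyl group) | O=CN1CCCC(O)(CCC1)[C@]23O[C@H]2C[C@@](C)(O)C[C@H]3CC=C | intermediate
16 | (1S,3S,5R,6R)-1,3-dihydroxy-3-methyl-14-oxo-5-(prop-2-en-1-yl)-10-azaspiro[5.8]tetradecane-10-carbaldehyde | O[C@H]1C[C@@](C)(O)C[C@@H](CC=C)[C@]12CCCN(C=O)CCCC2=O | intermediate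
17 | (1S,3S,5R,6R)-10-formyl-3-methyl-14-oxo-5-(prop-2-en-1-yl)-10-azaspiro[5.8]tetradecane-1,3-diyl diacetate | CC(=O)O[C@H]1C[C@@](C)(OC(C)=O)C[C@@H](CC=C)[C@]12CCCN(C=O)CCCC2=O | intermediate
18 | (1S,3S,5S,6R)-10-formyl-3-methyl-14-oxo-5-[(1,2,4-trioxolan-3-yl)methyl]-10-azaspiro[5.8]tetradecane-1,3-diyl diacetate (both epimers at the trioxolane carbon) | CC(=O)O[C@H]1C[C@@](C)(OC(C)=O)C[C@@H](CC2OCOO2)[C@]13CCCN(C=O)CCCC3=O | intermediate
19 | (1S,3S,5S,6R)-10-formyl-3-methyl-14-oxo-5-(2-oxoethyl)-10-azaspiro[5.8]tetradecane-1,3-diyl diacetate | CC(=O)O[C@H]1C[C@@](C)(OC(C)=O)C[C@@H](CC=O)[C@]12CCCN(C=O)CCCC2=O | intermediate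
20 | (4S,7S,12R,13S,15S) α-ketol: as 21 but C3 is CH2 and C4 carries OH (trans to C11); ring B cyclopentanone with C5=O, cis-fused to ring A; 13,15-diacetate; N-formyl | CC(=O)O[C@H]1C[C@@](C)(OC(C)=O)C[C@H]2CC(=O)[C@]3(O)CCCN(C=O)CCC[C@@]321 | intermediate
21 | CNP0137427.1, (3E,7S,12S,13S,15S): ring A cyclohexane with OAc at C13 and OAc/Me at C15, cis-fused ring B cyclopentanone (C5=O), nine-membered N-formyl azonine with exocyclic C4=C3 enone | CC(=O)O[C@H]1C[C@@](C)(OC(C)=O)C[C@H]2CC(=O)/C3=C/CCN(C=O)CCC[C@@]321 | target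

**Totals and risks**

Total step count: 11. Longest linear sequence: 9 steps (6 → 21, steps 3–11); the azocanone branch (1 → 5) adds 2 steps and joins at step 6.

The three steps most likely to fail:

Step 4 (the proposed new tethered SOMO allyl transfer; an eight-membered transition state and silyl ether stability toward the cerium oxidant are untested). The fallback uses known chemistry, sets out from 6 and returns at 14. Compound 6 is mono-ketalised (HC(OMe)3, MeOH, TsOH, then partial hydrolysis) to 4,4-dimethoxycyclohexan-1-one F1. The established intermolecular SOMO α-allylation (allyltrimethylsilane, the same imidazolidinone in the handedness required for F2, (NH4)2Ce(NO3)6, NaHCO3, DME, −20 °C) gives (2R)-4,4-dimethoxy-2-(prop-2-en-1-yl)cyclohexan-1-one F2. Condensation with 2,4,6-triisopropylbenzenesulfonohydrazide gives the trisylhydrazone F3. n-BuLi generates the vinyllithium F4, CeCl3 converts it into the vinylcerium dichloride F5, and addition to 5 gives the ketal carbinol F6. Wet silica/oxalic acid unmasks the β,γ-unsaturated ketone F7. MeCeCl2 at −78 °C then adds anti to the allyl group, which is held pseudoaxial by A(1,2) strain with the C12 substituent, so the new hydroxyl is cis to the allyl group and the product is 14. Here C7 comes from catalyst control and C15 from substrate control.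

Step 7 (the facial selectivity of the epoxidation decides both C12 and C13, and residual peroxide meets the Lewis acid in one pot). The fallback sets out from 14 and returns at 16 through isolated 15. Substrate direction is replaced by reagent control: Hf(OtBu)4 with a chiral bishydroxamic acid ligand and cumene hydroperoxide, a system made for tertiary allylic alcohols, with the ligand enantiomer matched to the required face. Epoxide 15 is purified and then rearranged in a separate operation with BF3·OEt2. No new compound is made.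

Step 10 (the hindered C4 ketone next to a quaternary centre may react slowly, and an aldol reaction of the C3 enolate with the aldehyde could compete). The fallback sets out from 19 and returns at 20. SmI2 (THF, −78 °C) effects ketyl pinacol coupling of the aldehyde and the ketone to the cis-4,5-diol F8. Parikh–Doering oxidation (SO3·pyridine, DMSO, Et3N) of the secondary C5 hydroxyl then gives 20.

**Further compounds**
F1 | step 4 | 4,4-dimethoxycyclohexan-1-one | COC1(OC)CCC(=O)CC1
F2 | step 4 | (2R)-4,4-dimethoxy-2-(prop-2-en-1-yl)cyclohexan-1-one | O=C1CCC(OC)(OC)C[C@H]1CC=C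
F3 | step 4 | N'-[(1E,2R)-4,4-dimethoxy-2-(prop-2-en-1-yl)cyclohexylidene]-2,4,6-tri(propan-2-yl)benzenesulfonohydrazide | CC(C)c1cc(C(C)C)c(S(=O)(=O)N/N=C2\CCC(OC)(OC)C[C@H]2CC=C)c(C(C)C)c1
F4 | step 4 | [(6R)-4,4-dimethoxy-6-(prop-2-en-1-yl)cyclohex-1-en-1-yl]lithium | [Li]C1=CCC(OC)(OC)C[C@H]1CC=C
F5 | step 4 | dichloro[(6R)-4,4-dimethoxy-6-(prop-2-en-1-yl)cyclohex-1-en-1-yl]cerium | Cl[Ce](Cl)C1=CCC(OC)(OC)C[C@H]1CC=C
F6 | step 4 | 5-[(6R)-4,4-dimethoxy-6-(prop-2-en-1-yl)cyclohex-1-en-1-yl]-5-hydroxyazocane-1-carbaldehyde | O=CN1CCCC(O)(CCC1)C1=CCC(OC)(OC)C[C@H]1CC=C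
F7 | step 4 | 5-hydroxy-5-[(6R)-4-oxo-6-(prop-2-en-1-yl)cyclohex-1-en-1-yl]azocane-1-carbaldehyde | O=CN1CCCC(O)(CCC1)C1=CCC(=O)C[C@H]1CC=C
F0 | step 7 | none | none
F8 | step 10 | (4S,5R,7R,12R,13S,15S)-4,5-cis-diol: as 20 but C5 carries OH and H instead of the ketone | CC(=O)O[C@H]1C[C@@](C)(OC(C)=O)C[C@H]2C[C@@H](O)[C@]3(O)CCCN(C=O)CCC[C@@]321
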